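In 2.5 s a flask can do two things to the substrate, open it and close it, and I want to know which of the two is still unfinished at the end.

- zeta: substrate 5.0 mM; fresh partner 1.10 equiv; coupling partner 1.10 equiv; time 2.5 s
- epsilon: substrate 5.0 mM; fresh partner 1.10 equiv; coupling partner 3.30 equiv; time 2.5 s

    substrate + coupling partner → open intermediate (k1 = 370 /M/s)
    coupling partner + fresh partner → second intermediate (k2 = 640 /M/s)
    open intermediate + second intermediate → product (k3 = 18 /M/s)
    coupling partner ⇌ dormant form (K4 = 2.7, k4 = 0.29 /s)

1. which of these there is most of at the end, counted by the substrate in it, zeta (product / open intermediate / substrate)
2. which of these there is most of at the end, counted by the substrate in it, epsilon (product / open intermediate / substrate)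
3. final amount of the leader among these, as a percentage of the substrate charged, in zeta
4. final amount of the leader among these, as a percentage of the substrate charged, in epsilon

The coupling partner is wanted by both substrate and fresh partner, and at the start the first step receives a fraction 0.345 of it. I fold this into one number, the catch 0.379: the coupling partner charge, in equivalents of substrate, times that starting share. In words, it is the fraction of the substrate that could open if the split stayed as it began. That value is for zeta; epsilon has 1.14. Substrate and fresh partner can together take 2.10 equivalents of coupling partner. Well below that charge the coupling partner is the limiting reagent, and the substrate left is about one minus the catch, so the crossing at which substrate gives way as leader lies at a catch of 0.5. Zeta's charge lies below that demand. I leave out the dormant form, because in zeta its forward half-life of 2.4 s is longer than the 0.20 s of the second step.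

So zeta keeps 62.1% of its substrate, and substrate leads. But one number isn't enough for epsilon, whose charge exceeds that demand: I expect the substrate to open, and the catch doesn't say how much closes again. Closing takes about 10.1 s with second intermediate at the fresh partner's charge, longer than the run. So I expect open intermediate to lead in epsilon, with 78.1% remaining.

The forecast gives substrate at 62% (57% to 67%) for zeta, and open intermediate at 81% (77% to 85%) for epsilon, where “the substrate is converted to open intermediate within a fraction of a second”. My epsilon figure lies below its figure.

Zeta ends with substrate leading at 60.5%, 1.6 percentage points under my figure, with 0.25% of its coupling partner left. Epsilon ends with open intermediate leading at 81.6%, 3.5 points over mine. Both lie inside the forecast's ranges. A neighbour of epsilon charged with 0.820 equiv of coupling partner has a catch of 0.282, which puts it below the crossing and leaves 71.8% of the substrate by the same reckoning. That flask ends with substrate leading at 71%, open intermediate at 26.3%, and coupling partner down to 0.17% of its charge.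

(The numbers of this flask are invented; the result is computed.)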